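**Retrosynthetic overview**

1. The array C5–OH / C6–C1′H(nPr)–CH2–CO2H is read as an opened δ-lactone. Target 14 comes from lactone 13, whose ring O5–C(=O)–CH2–C1′–C6–C5 is not in the target and is opened last.
2. Lactone 13 comes from phenol 11 and (E)-hex-2-enal by one carbene-catalysed oxidative [3+3] annulation. It forms C6–C1′ at the last free position of the hexasubstituted benzene ring, sets C1′ (R), and closes the temporary lactone onto O5.
3. The C8 prenyl group is sent from the same oxygen beforehand: O5-prenyl ether 8 gives 11 by para-Claisen–Cope rearrangement. O5 thus relays carbon first to its para position (C8), then to its ortho position (C6).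
4. The dihydropyranone ring (O1–C2 bond) is closed first, by alkaloid-catalysed oxa-Michael addition of tigloyl phenol 4 (sets C2 as S). C3 is then equilibrated to trans.
5. Ring order: benzene ring bought (1,3,5-trimethoxybenzene), then dihydropyranone, then temporary δ-lactone, then lactone opened.

Key step: step 7

Assumption: the sense of induction of quinidine (step 3) and of the triazolium catalyst (step 7) is assigned by analogy with related reactions. Both are available in both (pseudo)enantiomeric forms, and the form that gives the stated configuration is the one meant.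

**Route**

Step 1
Reactants: 1 1,3,5-trimethoxybenzene; 2 tigloyl chloride [(E)-2-methylbut-2-enoyl chloride]
Product: 3 (E)-2-methyl-1-(2,4,6-trimethoxyphenyl)but-2-en-1-one
Conditions: SnCl4 (1.1 equiv), CH2Cl2, −20 → 0 °C
Reagents that add atoms: none
Why: Friedel–Crafts acylation of a C3-symmetric, highly activated arene whose three free positions are equivalent; both ortho positions of the new ketone carry methoxy groups, so neither regioisomers nor a Nazarov closure can arise, and the (E)-tigloyl geometry is kept.

Step 2
Reactants: 3 (E)-2-methyl-1-(2,4,6-trimethoxyphenyl)but-2-en-1-one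
Product: 4 (E)-1-(2-hydroxy-4,6-dimethoxyphenyl)-2-methylbut-2-en-1-one
Conditions: BCl3 (1.2 equiv), CH2Cl2, −78 → 0 °C; then H2O
Reagents that add atoms: none
Why: Chelation-directed ether cleavage, in which BCl3 bound to the ketone oxygen removes one of the two equivalent ortho methyl groups through a six-membered boron chelate, while the para methoxy group cannot chelate and should stay.

Step 3
Reactants: 4 (E)-1-(2-hydroxy-4,6-dimethoxyphenyl)-2-methylbut-2-en-1-one
Product: 5 (2S,3R)-5,7-dimethoxy-2,3-dimethylchroman-4-one (cis)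
Conditions: quinidine (20 mol%), PhCl, 15 °C
Reagents that add atoms: none
Why: Cinchona-alkaloid-catalysed intramolecular oxa-Michael addition (6-endo-trig), in which the quinuclidine nitrogen activates the phenol and the C9 hydroxyl binds the enone so that oxygen adds to one face of the tigloyl β-carbon and sets C2 as S (quinidine being the pseudoenantiomer of quinine, which is associated with the 2R series in cyclisations of this type); the cis relationship from kinetic protonation at C3 is corrected in step 4, and any trans isomer carries the same C2 centre and converges there.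

Step 4
Reactants: 5 (2S,3R)-5,7-dimethoxy-2,3-dimethylchroman-4-one
Product: 6 (2S,3S)-5-hydroxy-7-methoxy-2,3-dimethylchroman-4-one (trans)
Conditions: MgI2 (3 equiv), Et2O–toluene, 80 °C; then 1 M HCl
Reagents that add atoms: none
Why: MgI2 chelates the C4 carbonyl and the peri methoxy oxygen so that iodide removes only that methyl group by SN2, and reversible enolisation of the magnesium-bound ketone should let the labile C3 centre settle in the more stable trans (2S,3S) arrangement, while C2 is not involved.

Step 5
Reactants: 6 (2S,3S)-5-hydroxy-7-methoxy-2,3-dimethylchroman-4-one; 7 prenol (3-methylbut-2-en-1-ol)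
Product: 8 (2S,3S)-7-methoxy-2,3-dimethyl-5-[(3-methylbut-2-en-1-yl)oxy]chroman-4-one
Conditions: PPh3 (1.5 equiv), DIAD (1.5 equiv), THF, 0 °C → rt
Reagents that add atoms: none
Why: Mitsunobu etherification of the chelated C5 phenol with a primary allylic alcohol under neutral conditions, which avoids base-induced retro-oxa-Michael opening of the chromanone; no stereocentre is touched.

Step 6
Reactants: 8 (2S,3S)-7-methoxy-2,3-dimethyl-5-[(3-methylbut-2-en-1-yl)oxy]chroman-4-one
Product: 11 (2S,3S)-5-hydroxy-7-methoxy-2,3-dimethyl-8-(3-methylbut-2-en-1-yl)chroman-4-one, via ortho-Claisen dienone 9 (not isolated), via para-Cope dienone 10 (not isolated)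
Conditions: Eu(fod)3 (10 mol%), CHCl3, 60 °C
Reagents that add atoms: none
Why: Lewis-acid-accelerated aromatic Claisen rearrangement to the C6 dienone 9, then Cope shift to C8 and tautomerisation (para-Claisen–Cope), where Eu(III) chelation of the C4/C5 dicarbonyl of 9 should favour the Cope shift over enolisation, as known for 5-O-prenyl chromanones of the flavanone type; C8 is the only para position.

Step 7
Reactants: 11 (2S,3S)-5-hydroxy-7-methoxy-2,3-dimethyl-8-(3-methylbut-2-en-1-yl)chroman-4-one; 12 (E)-hex-2-enal
Product: 13 (4R,8S,9S)-5-methoxy-8,9-dimethyl-6-(3-methylbut-2-en-1-yl)-4-propyl-3,4,8,9-tetrahydro-2H,10H-pyrano[2,3-f]chromene-2,10-dione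
Conditions: aminoindanol-derived N-mesityl triazolium tetrafluoroborate (10 mol%, single enantiomer), DBU (20 mol%), 3,3′,5,5′-tetra-tert-butyl-4,4′-diphenoquinone (1.2 equiv), 4 Å MS, toluene, rt
Reagents that add atoms: none
Why: Proposed new method: the carbene–enal adduct of 12 is oxidised by the diphenoquinone to a chiral α,β-unsaturated acyl azolium, the C5 phenoxide of 11 adds to its acyl carbon, and the aryl hemiacetal undergoes a Coates–Claisen-type [3,3] shift (or C6 adds directly in a Michael sense) that bonds the β-carbon to C6 before the dienone rearomatises and O5 is acylated with release of the carbene. The closest known reaction type is the carbene-catalysed oxidative [3+3] annulation of enals with naphthols and other stable enols to 4-substituted dihydrocoumarins and dihydropyranones; the extension is to a peri-chelated acylphloroglucinol phenol, whose C6 is still activated by O5 and O7 (ortho) and O1 (para). The δ-lactone closes by 6-exo-trig acyl substitution at the acyl azolium, and this temporary ring is what forces C–C bond formation ortho to O5. The new C1′ centre should be set by the catalyst, whose indane wall shields one face of the acyl azolium, independently of the remote C2 and C3 centres. Site selectivity is secured by the substrate, since C6 is the only unsubstituted ring carbon and the para position C8 is blocked by prenyl, and the soft acyl azolium should leave the prenyl alkene and the C4 ketone alone. Under the basic conditions C3 can only equilibrate towards the trans arrangement it already has.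

Step 8
Reactants: 13 (4R,8S,9S)-5-methoxy-8,9-dimethyl-6-(3-methylbut-2-en-1-yl)-4-propyl-3,4,8,9-tetrahydro-2H,10H-pyrano[2,3-f]chromene-2,10-dione
Product: 14 (3R)-3-[(2S,3S)-5-hydroxy-7-methoxy-2,3-dimethyl-8-(3-methylbut-2-en-1-yl)-4-oxo-3,4-dihydro-2H-chromen-6-yl]hexanoic acid (CNP0233409.1)
Conditions: LiOH·H2O (3 equiv), THF–H2O (3:1), 0 °C; then 1 M HCl to pH 3, 0 °C
Reagents that add atoms: lithium hydroxide, [Li+].[OH-]
Why: Saponification of the activated aryl ester should be fast at 0 °C, the phenoxide/carboxylate dianion should suppress enolisation at C3 and retro-oxa-Michael opening, and after mild acidification the C5 hydroxyl is held by its hydrogen bond to the C4 carbonyl, so the open acid and not the lactone should be obtained; no stereocentre is touched.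

**Compound list**

1 | 1,3,5-trimethoxybenzene | COc1cc(OC)cc(OC)c1 | starting material
2 | tigloyl chloride, (E)-2-methylbut-2-enoyl chloride | C/C=C(\C)C(=O)Cl | starting material
3 | (E)-2-methyl-1-(2,4,6-trimethoxyphenyl)but-2-en-1-one | C/C=C(\C)C(=O)c1c(OC)cc(OC)cc1OC | intermediate
4 | (E)-1-(2-hydroxy-4,6-dimethoxyphenyl)-2-methylbut-2-en-1-one | C/C=C(\C)C(=O)c1c(O)cc(OC)cc1OC | intermediate
5 | (2S,3R)-5,7-dimethoxy-2,3-dimethylchroman-4-one | COc1cc(OC)c2c(c1)O[C@@H](C)[C@@H](C)C2=O | intermediate
6 | (2S,3S)-5-hydroxy-7-methoxy-2,3-dimethylchroman-4-one | COc1cc(O)c2c(c1)O[C@@H](C)[C@H](C)C2=O | intermediate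
7 | prenol, 3-methylbut-2-en-1-ol | CC(C)=CCO | starting material
8 | (2S,3S)-7-methoxy-2,3-dimethyl-5-[(3-methylbut-2-en-1-yl)oxy]chroman-4-one | COc1cc(OCC=C(C)C)c2c(c1)O[C@@H](C)[C@H](C)C2=O | intermediate
9 | (2S,3S)-7-methoxy-2,3-dimethyl-6-(2-methylbut-3-en-2-yl)-2,3-dihydro-4H-chromene-4,5(6H)-dione (C6 configuration not defined) | COC1=CC(O[C@@H](C)[C@H](C)C2=O)=C2C(=O)C1C(C)(C)C=C | intermediate (not isolated)
10 | (2S,3S)-7-methoxy-2,3-dimethyl-8-(3-methylbut-2-en-1-yl)-2,3-dihydro-4H-chromene-4,5(8H)-dione (C8 configuration not defined) | COC1=CC(=O)C2=C(O[C@@H](C)[C@H](C)C2=O)C1CC=C(C)C | intermediate (not isolated)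
11 | (2S,3S)-5-hydroxy-7-methoxy-2,3-dimethyl-8-(3-methylbut-2-en-1-yl)chroman-4-one | COc1cc(O)c2c(c1CC=C(C)C)O[C@@H](C)[C@H](C)C2=O | intermediate
12 | (E)-hex-2-enal | CCC/C=C/C=O | starting material
13 | (4R,8S,9S)-5-methoxy-8,9-dimethyl-6-(3-methylbut-2-en-1-yl)-4-propyl-3,4,8,9-tetrahydro-2H,10H-pyrano[2,3-f]chromene-2,10-dione | CCC[C@@H]1CC(=O)Oc2c1c(OC)c(CC=C(C)C)c1c2C(=O)[C@@H](C)[C@H](C)O1 | intermediate
14 | (3R)-3-[(2S,3S)-5-hydroxy-7-methoxy-2,3-dimethyl-8-(3-methylbut-2-en-1-yl)-4-oxo-3,4-dihydro-2H-chromen-6-yl]hexanoic acid | CCC[C@H](CC(=O)O)c1c(O)c2c(c(CC=C(C)C)c1OC)O[C@@H](C)[C@H](C)C2=O | target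

**Step count and risks**

Total steps: 8. Longest linear sequence: 8 (1 → 14).

Steps most likely to fail:

1. Step 7 (Proposed new method). The chelated, doubly flanked phenol may be too weak a carbon nucleophile, so that the acyl azolium is lost to O-acylation or to oxidant-driven side reactions, or the facial selectivity with a β-alkyl enal may be poor. The fallback sets out from 11 and comes back at 14. Phenol 11 is condensed with ethyl hex-2-ynoate by Pd(0)-catalysed hydroarylation–lactonisation (Pd2(dba)3·CHCl3, NaOAc, HCO2H, rt) to the 4-propylcoumarin (8S,9S)-5-methoxy-8,9-dimethyl-6-(3-methylbut-2-en-1-yl)-4-propyl-8,9-dihydro-2H,10H-pyrano[2,3-f]chromene-2,10-dione F1. The coumarin is opened with NaOH in MeOH–H2O to disodium (Z)-3-[(2S,3S)-7-methoxy-2,3-dimethyl-8-(3-methylbut-2-en-1-yl)-5-oxido-4-oxochroman-6-yl]hex-2-enoate F2. This salt is hydrogenated with Ru(OAc)2(BINAP) (the enantiomer that gives 3R) under H2, a carboxylate-directed asymmetric hydrogenation of a β-aryl-β-alkyl acrylate that should leave the unfunctionalised prenyl alkene alone. Cold acidification then gives 14.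

2. Step 6. Enolisation of dienone 9 may outrun the Cope shift, which would place a 1,1-dimethylallyl group at C6 instead of prenyl at C8. The fallback sets out from 5 and comes back at 11. Chromanone 5 is iodinated (NIS, cat. TFA, MeCN) at C8, the site expected for a 5,7-dialkoxychroman-4-one because C6 is flanked by two methoxy groups, to give (2S,3R)-8-iodo-5,7-dimethoxy-2,3-dimethylchroman-4-one F3. Stille coupling with tributyl(3-methylbut-2-en-1-yl)stannane (Pd(PPh3)4, DMF, 90 °C) gives (2S,3R)-5,7-dimethoxy-2,3-dimethyl-8-(3-methylbut-2-en-1-yl)chroman-4-one F4. MgI2 under the conditions of step 4 then cleaves the C5 methyl ether and equilibrates C3, giving 11.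

3. Step 3. An uncatalysed background cyclisation or a weak catalyst–substrate fit may erode the enantioselectivity at C2. The fallback sets out from 1 and comes back at 6. Friedel–Crafts propionylation of 1 (propionyl chloride, SnCl4) gives 1-(2,4,6-trimethoxyphenyl)propan-1-one F5. A syn-selective diisopinocampheylboron enolate aldol with acetaldehyde (Ipc2BOTf of the appropriate enantiomer, i-Pr2NEt, −78 °C) gives (2S,3R)-3-hydroxy-2-methyl-1-(2,4,6-trimethoxyphenyl)butan-1-one F6. BCl3 at −78 °C removes one ortho methyl group to give (2S,3R)-3-hydroxy-1-(2-hydroxy-4,6-dimethoxyphenyl)-2-methylbutan-1-one F7. Intramolecular Mitsunobu etherification (PPh3, DIAD) with inversion at the carbinol gives (2S,3S)-5,7-dimethoxy-2,3-dimethylchroman-4-one F8. MgI2 as in step 4 then gives 6.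

**Further compounds**

F1 | step 7 | (8S,9S)-5-methoxy-8,9-dimethyl-6-(3-methylbut-2-en-1-yl)-4-propyl-8,9-dihydro-2H,10H-pyrano[2,3-f]chromene-2,10-dione | CCCC1=CC(=O)Oc2c1c(OC)c(CC=C(C)C)c1c2C(=O)[C@@H](C)[C@H](C)O1
F2 | step 7 | disodium (Z)-3-[(2S,3S)-7-methoxy-2,3-dimethyl-8-(3-methylbut-2-en-1-yl)-5-oxido-4-oxochroman-6-yl]hex-2-enoate | CCC/C(=C/C(=O)[O-])c1c([O-])c2c(c(CC=C(C)C)c1OC)O[C@@H](C)[C@H](C)C2=O.[Na+].[Na+]
F3 | step 6 | (2S,3R)-8-iodo-5,7-dimethoxy-2,3-dimethylchroman-4-one | COc1cc(OC)c2c(c1I)O[C@@H](C)[C@@H](C)C2=O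
F4 | step 6 | (2S,3R)-5,7-dimethoxy-2,3-dimethyl-8-(3-methylbut-2-en-1-yl)chroman-4-one | COc1cc(OC)c2c(c1CC=C(C)C)O[C@@H](C)[C@@H](C)C2=O
F5 | step 3 | 1-(2,4,6-trimethoxyphenyl)propan-1-one | CCC(=O)c1c(OC)cc(OC)cc1OC
F6 | step 3 | (2S,3R)-3-hydroxy-2-methyl-1-(2,4,6-trimethoxyphenyl)butan-1-one | C[C@@H](O)[C@H](C)C(=O)c1c(OC)cc(OC)cc1OC
F7 | step 3 | (2S,3R)-3-hydroxy-1-(2-hydroxy-4,6-dimethoxyphenyl)-2-methylbutan-1-one | C[C@@H](O)[C@H](C)C(=O)c1c(O)cc(OC)cc1OC
F8 | step 3 | (2S,3S)-5,7-dimethoxy-2,3-dimethylchroman-4-one | COc1cc(OC)c2c(c1)O[C@@H](C)[C@H](C)C2=O
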